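**Direct plan and its weak points**

A direct plan would make the C3–C1′ bond last: Suzuki coupling of the 3-iodochromone A1 (5,7-bis-MOM, 6-prenyl) with the chromenyl pinacol boronate A2 would give the tris-MOM isoflavone A3, and acid would unmask the target.
- Final removal of three MOM acetals with warm aqueous mineral acid: a prenyl group between two just-freed phenols and an electron-rich 2H-chromene would meet Brønsted acid at the last stage (chroman closure, chromene hydration).
- Linear build-up of the A-ring ketone behind A1: the third ring oxygen would be added by C–H borylation/oxidation, and two kinds of acetal put on and off only to tell the two ortho oxygens apart. That is about seven operations for two C–C bonds.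
- Dehydrogenation of a chroman to the chromene of A2 with a quinone oxidant: a redox correction of a ring made at the wrong oxidation level.

**Retrosynthetic overview of the new route**

1. Target 16 ⇐ tris-SEM isoflavone 15 ⇐ (key step) enaminone 13, in which the prenyl group sits on the oxygen that becomes O1. A para-Claisen–Cope shift carries it to C6 (the ring-A carbon para to C8a–O1, between the 5- and 7-oxygens), and the phenol it frees closes ring C through O1–C2.
2. 13 ⇐ chalcone epoxide 11 by a Lewis-acid 1,2-aroyl shift, which forms C3–C4; the C3–C1′ bond is never made, it comes as the aryl–CHO bond of aldehyde 9. 11 ⇐ aldol of acetophenone 4 with 9.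
3. Ring order: A bought (phloroacetophenone); B → pyran D (resorcinol + prenal, already a chromene); pyranone C last. There is no cross-coupling and no chromone before the key step.
4. Weak steps avoided by design: the ortho oxygens are told apart by the chelated OH of phloroacetophenone, and the prenyl ether is itself the protecting group of O1. The chromene is made at the right oxidation level. The remaining SEM ethers leave with fluoride, so no Brønsted acid is used after the prenyl group reaches carbon.

Key step: step 9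

Remark: the target has no stereocentre, so the single-enantiomer requirement is met by any route. The trans-epoxide 11 is used as the racemate; its two stereocentres and the alkene geometries of 10 and 13 are erased in later steps. SEM = [2-(trimethylsilyl)ethoxy]methyl.

**Route**

Step 1
Reactants: 1 1-(2,4,6-trihydroxyphenyl)ethan-1-one (phloroacetophenone)
Product: 2 1-[2-hydroxy-4,6-bis(SEM-oxy)phenyl]ethan-1-one
Conditions: SEMCl (2.1 equiv), i-Pr2NEt, CH2Cl2, 0 °C → rt
Reagents that add atoms: 2-(trimethylsilyl)ethoxymethyl chloride, C[Si](C)(C)CCOCCl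
Why: Base-mediated O-alkylation (acetalisation) caps the 4-OH and one ortho OH, after which the last ortho OH is locked in a hydrogen bond to the acetyl group and stays free; this one operation tells the two ortho oxygens apart.

Step 2
Reactants: 2 1-[2-hydroxy-4,6-bis(SEM-oxy)phenyl]ethan-1-one; 3 3-methylbut-2-en-1-ol (prenol)
Product: 4 1-[2-[(3-methylbut-2-en-1-yl)oxy]-4,6-bis(SEM-oxy)phenyl]ethan-1-one
Conditions: PPh3, DIAD, THF, 0 °C → rt
Reagents that add atoms: none
Why: Mitsunobu etherification (SN2 at the primary allylic carbon, neutral medium, no C-alkylation) places the prenyl group on the oxygen that is to become O1, where it also serves as that oxygen's protecting group.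

Step 3
Reactants: 5 resorcinol; 6 3-methylbut-2-enal
Product: 7 2,2-dimethyl-2H-chromen-7-ol
Conditions: pyridine, 140 °C, sealed vessel; resorcinol used in twofold excess
Reagents that add atoms: none
Why: Pyridine-mediated chromenylation: ortho C-alkylation of resorcinol at C4 by the enal, dehydration (loss of one water) to an o-quinone methide and oxa-6π electrocyclisation give the 2H-chromene directly; the excess of resorcinol limits double annulation and the minor 5-hydroxy isomer is removed by chromatography.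

Step 4
Reactants: 7 2,2-dimethyl-2H-chromen-7-ol
Product: 8 7-hydroxy-2,2-dimethyl-2H-chromene-6-carbaldehyde
Conditions: MgCl2, Et3N, (CH2O)n, MeCN, reflux; dilute HCl work-up
Reagents that add atoms: paraformaldehyde (formaldehyde), C=O
Why: Magnesium-mediated ortho-formylation (Casnati–Skattebøl) goes through the magnesium phenoxide, which delivers formaldehyde only to an ortho carbon and should prefer C6 (one neighbour, para to the ring oxygen) over C8 (between two oxygens); the basic medium spares the chromene.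

Step 5
Reactants: 8 7-hydroxy-2,2-dimethyl-2H-chromene-6-carbaldehyde
Product: 9 2,2-dimethyl-7-(SEM-oxy)-2H-chromene-6-carbaldehyde
Conditions: SEMCl, i-Pr2NEt, CH2Cl2, 0 °C → rt
Reagents that add atoms: 2-(trimethylsilyl)ethoxymethyl chloride, C[Si](C)(C)CCOCCl
Why: O-alkylation with SEMCl masks the phenol, which would otherwise open the later epoxide through an o-quinone methide and close a benzofuran at the ketoaldehyde stage.

Step 6
Reactants: 4 1-[2-(prenyloxy)-4,6-bis(SEM-oxy)phenyl]ethan-1-one; 9 2,2-dimethyl-7-(SEM-oxy)-2H-chromene-6-carbaldehyde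
Product: 10 (2E)-3-[2,2-dimethyl-7-(SEM-oxy)-2H-chromen-6-yl]-1-[2-(prenyloxy)-4,6-bis(SEM-oxy)phenyl]prop-2-en-1-one
Conditions: KOH, EtOH/H2O, rt
Reagents that add atoms: none
Why: Claisen–Schmidt aldol condensation of the methyl ketone with the non-enolisable aldehyde gives the E-enone by E1cB dehydration; SEM acetals, the prenyl ether and the chromene are stable to aqueous-alcoholic base, and no free ortho OH is present to close a flavanone.

Step 7
Reactants: 10 the (E)-chalcone
Product: 11 rac-[(2S,3R)-3-[2,2-dimethyl-7-(SEM-oxy)-2H-chromen-6-yl]oxiran-2-yl][2-(prenyloxy)-4,6-bis(SEM-oxy)phenyl]methanone (trans-epoxide, racemate)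
Conditions: 30 % H2O2, 2 M NaOH, THF/MeOH, 0 °C → rt; used crude
Reagents that add atoms: hydrogen peroxide, OO
Why: Weitz–Scheffer nucleophilic epoxidation: hydroperoxide anion adds only to the electron-poor enone (the prenyl and chromene alkenes are electron-rich and inert), and stepwise ring closure from the E-enone gives the trans-epoxide as the racemate.

Step 8
Reactants: 11 the trans-epoxide
Product: 13 (2E)-2-[2,2-dimethyl-7-(SEM-oxy)-2H-chromen-6-yl]-1-[2-(prenyloxy)-4,6-bis(SEM-oxy)phenyl]-3-(pyrrolidin-1-yl)prop-2-en-1-one, via 2-[2,2-dimethyl-7-(SEM-oxy)-2H-chromen-6-yl]-3-oxo-3-[2-(prenyloxy)-4,6-bis(SEM-oxy)phenyl]propanal 12 (not isolated)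
Conditions: BF3·OEt2 (0.5 equiv), CH2Cl2, −78 → −40 °C, 15 min; then pyrrolidine (4 equiv), 4 Å MS, −40 °C → rt
Reagents that add atoms: pyrrolidine, C1CCNC1
Why: Lewis-acid rearrangement of a chalcone epoxide (House/Meinwald-type semipinacol): the Cβ–O bond ionises toward the cation stabilised by the 2,4-dioxygenated chromenyl ring, the aroyl group shifts from Cα to Cβ to form the C3–C4 bond and ketoaldehyde 12, and pyrrolidine condenses at the formyl carbon with loss of water to the push–pull enaminone, which stores the future C2 and erases both stereocentres.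

Step 9
Reactants: 13 the O-prenyl enaminone
Product: 15 3-[2,2-dimethyl-7-(SEM-oxy)-2H-chromen-6-yl]-6-(3-methylbut-2-en-1-yl)-5,7-bis(SEM-oxy)-4H-chromen-4-one, via (2E)-2-[2,2-dimethyl-7-(SEM-oxy)-2H-chromen-6-yl]-1-[6-hydroxy-3-(3-methylbut-2-en-1-yl)-2,4-bis(SEM-oxy)phenyl]-3-(pyrrolidin-1-yl)prop-2-en-1-one 14 (not isolated)
Conditions: N,N-diethylaniline (degassed, 0.05 M), 195 °C, slow argon stream, 3 h
Reagents that add atoms: none
Why: On heating, the aryl prenyl ether undergoes an aromatic Claisen rearrangement to the ortho dienone (1,1-dimethylallyl on the future C8), which is crowded and slow to enolise in the aprotic amine, so it goes on by a Cope [3,3] shift to the para carbon (future C6) and aromatises to phenol 14; this phenol is ortho to the vinylogous-amide carbonyl and adds to the enaminone β-carbon, and loss of pyrrolidine closes ring C through O1–C2. The closest known reaction types are the para-Claisen–Cope rearrangement of 2-prenyloxy-4,6-dialkoxyaryl ketones in hot N,N-dialkylaniline and the tandem Claisen/6-endo cyclisation of 2-allyloxyaryl enaminones to chromones. Ring C closes in the 6-endo-trig mode by conjugate addition/β-elimination, and no stereocentre is formed. Two selectivities are needed: prenyl to the para carbon and not the ortho carbon, and ring closure through the oxygen para to the prenyl group and not through the other ortho oxygen. The first should follow from the reversibility of the ortho step and the relief of strain in the Cope step (a CH2-linked prenyl between the two SEM-oxy groups instead of a quaternary 1,1-dimethylallyl); the second is automatic, because the only free phenol is the one the prenyl group has just left and the other ortho oxygen stays SEM-protected. SEM acetals, the chromene and the C-prenyl group are thermally inert under these conditions, and the argon stream removes pyrrolidine so that the chromone does not reopen.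

Step 10
Reactants: 15 the tris-SEM isoflavone
Product: 16 5,7-dihydroxy-3-(7-hydroxy-2,2-dimethyl-2H-chromen-6-yl)-6-(3-methylbut-2-en-1-yl)-4H-chromen-4-one (Krausianone 2)
Conditions: TBAF (excess), dimedone (6.5 equiv), DMPU/THF, 60 °C; aq NH4Cl work-up
Reagents that add atoms: none
Why: Fluoride-induced fragmentation of the three SEM acetals (attack at silicon, loss of ethene and formaldehyde) frees the phenols without acid, so the C6 prenyl group between two new phenols and the chromene never meet a Brønsted acid; dimedone traps the formaldehyde before it can hydroxymethylate the electron-rich rings.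

**Compound list**

1 | 1-(2,4,6-trihydroxyphenyl)ethan-1-one (phloroacetophenone) | CC(=O)c1c(O)cc(O)cc1O | starting material
2 | 1-[2-hydroxy-4,6-bis(SEM-oxy)phenyl]ethan-1-one | CC(=O)c1c(O)cc(OCOCC[Si](C)(C)C)cc1OCOCC[Si](C)(C)C | intermediate
3 | 3-methylbut-2-en-1-ol (prenol) | CC(C)=CCO | starting material
4 | 1-[2-[(3-methylbut-2-en-1-yl)oxy]-4,6-bis(SEM-oxy)phenyl]ethan-1-one | CC(=O)c1c(OCC=C(C)C)cc(OCOCC[Si](C)(C)C)cc1OCOCC[Si](C)(C)C | intermediate
5 | resorcinol | Oc1cccc(O)c1 | starting material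
6 | 3-methylbut-2-enal | CC(C)=CC=O | starting material
7 | 2,2-dimethyl-2H-chromen-7-ol | CC1(C)C=Cc2ccc(O)cc2O1 | intermediate
8 | 7-hydroxy-2,2-dimethyl-2H-chromene-6-carbaldehyde | CC1(C)C=Cc2cc(C=O)c(O)cc2O1 | intermediate
9 | 2,2-dimethyl-7-(SEM-oxy)-2H-chromene-6-carbaldehyde | CC1(C)C=Cc2cc(C=O)c(OCOCC[Si](C)(C)C)cc2O1 | intermediate
10 | (2E)-3-[2,2-dimethyl-7-(SEM-oxy)-2H-chromen-6-yl]-1-[2-(prenyloxy)-4,6-bis(SEM-oxy)phenyl]prop-2-en-1-one | O=C(/C=C/c1cc2C=CC(C)(C)Oc2cc1OCOCC[Si](C)(C)C)c1c(OCC=C(C)C)cc(OCOCC[Si](C)(C)C)cc1OCOCC[Si](C)(C)C | intermediate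
11 | rac-[(2S,3R)-3-[2,2-dimethyl-7-(SEM-oxy)-2H-chromen-6-yl]oxiran-2-yl][2-(prenyloxy)-4,6-bis(SEM-oxy)phenyl]methanone (trans; racemate, one enantiomer drawn) | O=C(c1c(OCC=C(C)C)cc(OCOCC[Si](C)(C)C)cc1OCOCC[Si](C)(C)C)[C@H]1O[C@@H]1c1cc2C=CC(C)(C)Oc2cc1OCOCC[Si](C)(C)C | intermediate
12 | 2-[2,2-dimethyl-7-(SEM-oxy)-2H-chromen-6-yl]-3-oxo-3-[2-(prenyloxy)-4,6-bis(SEM-oxy)phenyl]propanal (racemic, enolisable; not isolated) | O=CC(c1cc2C=CC(C)(C)Oc2cc1OCOCC[Si](C)(C)C)C(=O)c1c(OCC=C(C)C)cc(OCOCC[Si](C)(C)C)cc1OCOCC[Si](C)(C)C | intermediate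
13 | (2E)-2-[2,2-dimethyl-7-(SEM-oxy)-2H-chromen-6-yl]-1-[2-(prenyloxy)-4,6-bis(SEM-oxy)phenyl]-3-(pyrrolidin-1-yl)prop-2-en-1-one | O=C(c1c(OCC=C(C)C)cc(OCOCC[Si](C)(C)C)cc1OCOCC[Si](C)(C)C)/C(c1cc2C=CC(C)(C)Oc2cc1OCOCC[Si](C)(C)C)=C/N1CCCC1 | intermediate
14 | (2E)-2-[2,2-dimethyl-7-(SEM-oxy)-2H-chromen-6-yl]-1-[6-hydroxy-3-(3-methylbut-2-en-1-yl)-2,4-bis(SEM-oxy)phenyl]-3-(pyrrolidin-1-yl)prop-2-en-1-one (not isolated) | O=C(c1c(O)cc(OCOCC[Si](C)(C)C)c(CC=C(C)C)c1OCOCC[Si](C)(C)C)/C(c1cc2C=CC(C)(C)Oc2cc1OCOCC[Si](C)(C)C)=C/N1CCCC1 | intermediate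
15 | 3-[2,2-dimethyl-7-(SEM-oxy)-2H-chromen-6-yl]-6-(3-methylbut-2-en-1-yl)-5,7-bis(SEM-oxy)-4H-chromen-4-one | CC(C)=CCc1c(OCOCC[Si](C)(C)C)cc2occ(-c3cc4C=CC(C)(C)Oc4cc3OCOCC[Si](C)(C)C)c(=O)c2c1OCOCC[Si](C)(C)C | intermediate
16 | Krausianone 2 | CC(C)=CCc1c(O)cc2occ(-c3cc4c(cc3O)OC(C)(C)C=C4)c(=O)c2c1O | target

**Step count**

Total: 10 steps. Longest linear sequence: 8 steps (steps 3–10, from resorcinol).

**Steps most likely to fail, with fallbacks**

Step 8 (aroyl shift). The Lewis acid may ionise the aryl prenyl ether or an SEM acetal, the benzylic cation may be trapped by the neighbouring acetal oxygen, or hydride may shift instead of aroyl (giving a 1,2-diketone). The fallback sets out from ketone 4 and reaches 13 without any Lewis acid, through the deoxybenzoin. 4-Bromoresorcinol F6 would be annulated with 3-methylbut-2-enal 6 (pyridine, 140 °C) to 6-bromo-2,2-dimethyl-2H-chromen-7-ol F7 and protected (SEMCl, i-Pr2NEt) as its SEM ether F8. Palladium-catalysed α-arylation of 4 with F8 (Pd2(dba)3, XPhos, NaOt-Bu, toluene, 80 °C) should give 2-[2,2-dimethyl-7-(SEM-oxy)-2H-chromen-6-yl]-1-[2-(prenyloxy)-4,6-bis(SEM-oxy)phenyl]ethan-1-one F9; the trisubstituted prenyl ether should ionise at the bulky-phosphine Pd(0) far more slowly than the aryl bromide adds oxidatively. Heating F9 with DMF dimethyl acetal and pyrrolidine (90 °C) would give 13, where the route is rejoined.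

Step 9 (key step). The ortho dienone may enolise before the Cope shift (1,1-dimethylallyl at the future C8), the prenyl ether may fragment with loss of isoprene, or the enaminone may degrade at 195 °C. The fallback sets out from 4 and carries out the prenyl relay on the simple acetophenone, with an allyl ether standing in for the prenyl ether on O1. Heating 4 (N,N-diethylaniline, 195 °C) would give 1-[6-hydroxy-3-(3-methylbut-2-en-1-yl)-2,4-bis(SEM-oxy)phenyl]ethan-1-one F1. Allylation (allyl bromide, K2CO3, DMF) gives the allyl ether F2, and Claisen–Schmidt condensation with 9 gives the chalcone F3. Alkaline H2O2 gives the trans-epoxide F4, and BF3·OEt2 followed by pyrrolidine gives the O-allyl enaminone F5. No aryl prenyl ether is present in that Lewis-acid step. Pd(PPh3)4/morpholine at rt then removes the allyl group to give phenol 14, which cyclises on gentle warming; the route is rejoined at 15.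

Step 7 (epoxidation). Hydroperoxide may add sluggishly to the hindered, donor-substituted enone, or the very electron-rich epoxide may be solvolysed in the aqueous-alcoholic base. The fallback sets out from 4 and forms the C–C bond and the epoxide together under anhydrous conditions. α-Chlorination of the lithium enolate of 4 (LiHMDS, THF, −78 °C; then TsCl) would give 2-chloro-1-[2-(prenyloxy)-4,6-bis(SEM-oxy)phenyl]ethan-1-one F10. Darzens condensation of F10 with aldehyde 9 (LiHMDS, THF, −78 → 0 °C) should give the trans-epoxy ketone 11, where the route is rejoined.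

**Further compounds**

F1 | step 9 | 1-[6-hydroxy-3-(3-methylbut-2-en-1-yl)-2,4-bis(SEM-oxy)phenyl]ethan-1-one | CC(=O)c1c(O)cc(OCOCC[Si](C)(C)C)c(CC=C(C)C)c1OCOCC[Si](C)(C)C
F2 | step 9 | 1-[6-(allyloxy)-3-(3-methylbut-2-en-1-yl)-2,4-bis(SEM-oxy)phenyl]ethan-1-one | CC(=O)c1c(OCC=C)cc(OCOCC[Si](C)(C)C)c(CC=C(C)C)c1OCOCC[Si](C)(C)C
F3 | step 9 | (2E)-1-[6-(allyloxy)-3-(3-methylbut-2-en-1-yl)-2,4-bis(SEM-oxy)phenyl]-3-[2,2-dimethyl-7-(SEM-oxy)-2H-chromen-6-yl]prop-2-en-1-one | O=C(/C=C/c1cc2C=CC(C)(C)Oc2cc1OCOCC[Si](C)(C)C)c1c(OCC=C)cc(OCOCC[Si](C)(C)C)c(CC=C(C)C)c1OCOCC[Si](C)(C)C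
F4 | step 9 | rac-[(2S,3R)-3-[2,2-dimethyl-7-(SEM-oxy)-2H-chromen-6-yl]oxiran-2-yl][6-(allyloxy)-3-(3-methylbut-2-en-1-yl)-2,4-bis(SEM-oxy)phenyl]methanone | O=C(c1c(OCC=C)cc(OCOCC[Si](C)(C)C)c(CC=C(C)C)c1OCOCC[Si](C)(C)C)[C@H]1O[C@@H]1c1cc2C=CC(C)(C)Oc2cc1OCOCC[Si](C)(C)C
F5 | step 9 | (2E)-1-[6-(allyloxy)-3-(3-methylbut-2-en-1-yl)-2,4-bis(SEM-oxy)phenyl]-2-[2,2-dimethyl-7-(SEM-oxy)-2H-chromen-6-yl]-3-(pyrrolidin-1-yl)prop-2-en-1-one | O=C(c1c(OCC=C)cc(OCOCC[Si](C)(C)C)c(CC=C(C)C)c1OCOCC[Si](C)(C)C)/C(c1cc2C=CC(C)(C)Oc2cc1OCOCC[Si](C)(C)C)=C/N1CCCC1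
F6 | step 8 | 4-bromobenzene-1,3-diol (4-bromoresorcinol) | Oc1ccc(Br)c(O)c1
F7 | step 8 | 6-bromo-2,2-dimethyl-2H-chromen-7-ol | CC1(C)C=Cc2cc(Br)c(O)cc2O1
F8 | step 8 | 6-bromo-2,2-dimethyl-7-(SEM-oxy)-2H-chromene | CC1(C)C=Cc2cc(Br)c(OCOCC[Si](C)(C)C)cc2O1
F9 | step 8 | 2-[2,2-dimethyl-7-(SEM-oxy)-2H-chromen-6-yl]-1-[2-(prenyloxy)-4,6-bis(SEM-oxy)phenyl]ethan-1-one | O=C(Cc1cc2C=CC(C)(C)Oc2cc1OCOCC[Si](C)(C)C)c1c(OCC=C(C)C)cc(OCOCC[Si](C)(C)C)cc1OCOCC[Si](C)(C)C
F10 | step 7 | 2-chloro-1-[2-(prenyloxy)-4,6-bis(SEM-oxy)phenyl]ethan-1-one | O=C(CCl)c1c(OCC=C(C)C)cc(OCOCC[Si](C)(C)C)cc1OCOCC[Si](C)(C)C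
A1 | direct plan | 3-iodo-5,7-bis(methoxymethoxy)-6-(3-methylbut-2-en-1-yl)-4H-chromen-4-one | COCOc1cc2occ(I)c(=O)c2c(OCOC)c1CC=C(C)C
A2 | direct plan | 2-[7-(methoxymethoxy)-2,2-dimethyl-2H-chromen-6-yl]-4,4,5,5-tetramethyl-1,3,2-dioxaborolane | COCOc1cc2OC(C)(C)C=Cc2cc1B1OC(C)(C)C(C)(C)O1
A3 | direct plan | 3-[7-(methoxymethoxy)-2,2-dimethyl-2H-chromen-6-yl]-5,7-bis(methoxymethoxy)-6-(3-methylbut-2-en-1-yl)-4H-chromen-4-one | COCOc1cc2OC(C)(C)C=Cc2cc1-c1coc2cc(OCOC)c(CC=C(C)C)c(OCOC)c2c1=O
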